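## Structural features

The target is a flavanone: a benzene ring A fused to a dihydropyranone ring C (O1, C2, C3, C4, C4a, C8a), with an unsubstituted phenyl ring B on C2. Ring A is fully substituted except for C5–H: prenyl groups at C6 and C8 flank the free C7 hydroxyl, and the C8 prenyl also stands ortho to the ring oxygen O1. The only stereocentre is C2 (S), a benzylic carbon that carries the aryl ether oxygen and stands β to the C4 ketone, so no neighbouring stereocentre can guide its formation. This arrangement is the fragile point: base opens the β-aryloxy ketone to the 2'-hydroxychalcone by retro-oxa-Michael reaction and reclosure returns racemate, while acid turns an ortho-prenylphenol into a 2,2-dimethylchroman and can ionise the benzylic C2–O bond. The trisubstituted prenyl alkenes also rule out hydrogenolysis, electrophilic halogen and peracid reagents. The real difficulty is therefore to deliver C2 as one enantiomer and keep it so while two acid-sensitive prenyl groups and a hindered phenol are carried along. The key step exploits the fact that C2 is a carbinol-type carbon 1,3 to the C4 carbonyl: with C4 reversed in polarity as a dithiane-stabilised acyl anion, C3–C4 is made by opening a phenyl-substituted epoxide at its CH2 end, so C2 arrives with its oxygen and configuration in place and C4 stays masked until ring C is closed.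

## Logic of the disconnections

**15 ⇒ 14.** The C7 O–H is traced back to an O–Si bond. A free phenol between two prenyl groups would be alkylated, oxidised or cyclised by reagents needed earlier, so it stays capped to the end. Nothing is gained in skeleton, but every earlier step then works on a neutral ring A. The demand is that silicon leaves without free base, because 14 already holds the β-aryloxy ketone; the fluoride must be buffered.

**14 ⇒ 13.** The C4 carbonyl is traced back to two C4–S bonds of a cyclic dithioketal. While C4 is not a carbonyl, C3 is not acidic and O1 cannot be expelled, so C2 is safe during and after ring closure. The dithioketal is also what the umpolung step leaves behind, so it costs no extra step to install. The demand is an unmasking that is neither oxidative nor strongly acidic, because of the alkenes and the silyl ether.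

**13 ⇒ 12.** The O1–C2 bond of ring C is cut. Forming it by SN2 displacement at C2 lets a ready-made carbinol stereocentre be transferred with inversion, and it opens ring C to an acyclic phenol–carbinol. The forward step must be a clean intramolecular SN2 reaction without ionisation at benzylic C2. The oxygen that becomes O1 must be free while the C7 oxygen stays capped.

**12 ⇒ 11.** Only the O–allyl bond on the future O1 is changed. This oxygen must be capped during the carbanion chemistry and freed afterwards beside an ortho prenyl group, a benzylic carbinol, an aryl silyl ether and a dithioketal. An acetal-type group such as methoxymethyl would need acid for removal, which closes ortho-prenylphenols to chromans and endangers the carbinol; it would also not survive thiol with Lewis acid. A silyl group would shift from oxygen to the adjacent carbanion. An allyl ether avoids all three problems. The demand is that palladium-catalysed allyl transfer works next to two sulfur atoms.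

**11 ⇒ 8 + 9 (through 10).** The C3–C4 bond is cut. The hydroxyl on C2 is 1,3 to C4, the pattern produced when an acyl anion opens an epoxide. The cut separates ring A with C4 from the C2–C3–phenyl unit, which is available as a single enantiomer, so the stereocentre is bought and the synthesis is convergent. The demands are that 10 forms only at the dithiane carbon, attacks only the CH2 terminus of 9, and meets no electrophilic or transferable group within 8.

**8 ⇒ 6 + 7.** Two C–S bonds are cut, returning the dithiane to the formyl group. The thiol and Lewis acid needed forward must find no free ortho-prenylphenol and no acetal, which is why both oxygens are capped first with acid-insensitive groups.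

**6 ⇒ 5 ⇒ 4.** The O–allyl bond and then the O–Si bond are cut. The two hydroxyls of 4 differ, one being chelated to the formyl group, so they can be capped in sequence without a regiochemical separation. Silicon goes first onto the free, more acidic hydroxyl; it must be bulky enough to survive the carbonate base of the allylation and the organolithium base later.

**4 ⇒ 1 + 2 (through 3).** The two aryl–CH2 bonds at C6 and C8 are cut. Both carbons are ortho or para to both oxygens and are the natural nucleophilic sites of the resorcinol nucleus. This reduces ring A to a commodity compound that already carries the C4 carbon and both oxygens. The demand is C-alkylation over O-alkylation, twice, so two molecules of 2 are consumed for each molecule of 1, the first giving 3 and the second 4. This is the least efficient step and is placed first for that reason.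

## Other disconnections considered

Alternative 1: The cut runs through ring A itself (C7–C8, C4a–C8a and C6–C7), leading back to the diazo enone A1 and the prenyl-substituted siloxyalkyne A2.

- **Forward step.** Irradiation of A1 would trigger a Wolff rearrangement to a vinylketene. This adds A2 in a [2+2] sense (ketene carbon C7 to the prenyl-bearing alkyne carbon C8, ketene α-carbon C4a to the siloxy-bearing carbon C8a). 4π opening of the four-membered ring, 6π closure (C6–C7) and tautomerisation would give the phenol A3 (Danheiser benzannulation).
- **In favour.** Each prenyl group comes in on its own acyclic fragment, so the substitution pattern of ring A is fixed by connectivity. On regiocontrol in ring A this is better than step 1 of the chosen plan. The neutral photochemical and thermal conditions suit the prenyl groups at least as well as anything in the chosen plan.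
- **Against.** It solves the part of the molecule that is otherwise accessible by aromatic substitution. A3 has no carbon at C4a, carries its silyl group on the oxygen destined to become O1 and has the C7 hydroxyl free. That is the reverse of the pattern the later chemistry needs, so a protecting-group exchange and a C-acylation or formylation must follow. Ring C and C2 are untouched, so an enantioselective step of the kind used in the chosen plan or in alternative 3 must still be added. A1 is a skipped dienone whose doubly allylic CH2 group is acidic, so its prenyl alkene could slide into conjugation with the enone under the basic conditions of a diazo transfer.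
- **Comparison.** Structurally it addresses ring A only. Mechanistically the pericyclic cascade is sound but rests on a sensitive precursor. In step economy it is clearly longer, since A1 and A2 each need several steps before the route reaches the stage of 4.

Alternative 2: The cut removes C3–C4 and O1–C2 together, taking ring C apart into an ortho-quinone methide and styrene A5.

- **Forward step.** A chiral BINOL-derived N-triflylphosphoramide would ionise the acetal A4 to a 4-methoxy ortho-quinone methide, an aryl oxocarbenium ion paired with the chiral anion. A5 would add through its CH2 terminus to C4 and the phenol oxygen would close on the benzylic carbon in an asynchronous [4+2] process to give the 2,4-cis flavan A6.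
- **In favour.** Ring C and the C2 stereocentre would be made in one catalytic, convergent step from a cheap alkene. Only C2 matters, because C4 is oxidised later. On bonds formed per step and on convergence this is better than the chosen plan. It also needs no dithiane and no stoichiometric chiral material.
- **Against.** The chemistry is cationic, which is what this substrate tolerates least. The free phenol of A4 is ortho to the C8 prenyl group and strong acid would close it to a chroman. The trisubstituted prenyl alkenes are better π-nucleophiles than A5. The para silyloxy group stabilises the cation and lowers its reactivity towards a weak nucleophile. Enantiofacial control at C2 would have to be exerted during closure onto a benzylic cation. Turning the C4 methyl ether into the ketone needs two further steps at a benzylic position, beside an acid-sensitive C2–O bond.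
- **Comparison.** Supply of ring A is equal, since A4 comes from 4 by silylation and acetal formation. In step economy it would be about two steps shorter than the chosen plan. In mechanism it is less secure, because the chosen plan is anionic or neutral throughout and takes its configuration from a purchased epoxide and an SN2 inversion.

Alternative 3: The cut is the bond between C2 and ring B.

- **Forward step.** Phenylboronic acid A8 would transmetalate to a monovalent rhodium centre carrying a chiral bicyclic diene. The chromone A7 binds through C2=C3, the phenyl group migrates to C2 on the face set by the diene, and protonation of the rhodium oxa-π-allyl gives A9.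
- **In favour.** A9 differs from 14 only in the silyl group and is one deprotection from 15. No dithiane, no protecting group on the O1 oxygen and no Mitsunobu closure are needed. The reaction class is established for chromones and either enantiomer is accessible. In step economy and atom economy it is better than the chosen plan, at roughly five or six steps. Supply of ring A is equal, since A7 would be built from a methyl ketone made by the same prenylation that gives 4.
- **Against.** A7 is a weaker acceptor than a simple chromone because the 7-oxygen donates into the pyranone, and it carries a substituent at C8 next to O1. Forcing conditions would leave the flavanone product with boronate and base, which is where retro-oxa-Michael opening erodes the C2 configuration. Facial selectivity for this substitution pattern rests on analogy. The chromone synthesis itself usually includes an acid-promoted cyclisation in the presence of the prenyl groups.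
- **Comparison.** This is the strongest competitor. The chosen plan is preferred only because its configuration does not depend on catalyst control or on product stability under the reaction conditions.

Key step: step 5

Remark: prenyl means 3-methylbut-2-en-1-yl; in the discussion the atoms of every intermediate are referred to by the flavanone numbering of the atoms they become (O1, C2, C3, C4, C4a, C5–C8, C8a), while locants inside compound names are those of the name; (S)-styrene oxide of high enantiomeric purity is taken as a commercial material.

## Route

Step 1
Reactants: 1 2,4-dihydroxybenzaldehyde; 2 prenyl bromide (1-bromo-3-methylbut-2-ene)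
Product: 4 2,4-dihydroxy-3,5-diprenylbenzaldehyde, via 2,4-dihydroxy-3-prenylbenzaldehyde 3 (not isolated)
Conditions: 2 (2.4 equiv), 10% aq. KOH, 0 °C → rt
Reagents that add atoms: prenyl bromide (second equivalent of 2), CC(C)=CCBr
Why: C-alkylation of a resorcinolate (phenoxide C-prenylation): in water the phenoxide oxygens are hydrogen-bonded, which steers the allylic bromide to ring positions 3 and 5 of the benzaldehyde (the future C8 and C6), the only free ring carbons activated by both oxygens. The first equivalent of 2 gives 3 and the second alkylates its remaining activated position, while a first attack at position 5 would converge on the same product. The yield should be modest, which is acceptable for a first step on commodity materials.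

Step 2
Reactants: 4 2,4-dihydroxy-3,5-diprenylbenzaldehyde
Product: 5 2-hydroxy-3,5-diprenyl-4-(triisopropylsilyloxy)benzaldehyde
Conditions: TIPSCl (1.1 equiv), imidazole, DMF, rt
Reagents that add atoms: chlorotriisopropylsilane, CC(C)[Si](Cl)(C(C)C)C(C)C
Why: Regioselective O-silylation: the 4-hydroxyl is the more acidic and is not held in the hydrogen bond to the formyl group that deactivates the 2-hydroxyl, so one equivalent of the silyl chloride should go to the 4-oxygen (the future C7 oxygen). The triisopropylsilyl group is chosen because it must survive K2CO3 in step 3 and n-BuLi in step 5.

Step 3
Reactants: 5 2-hydroxy-3,5-diprenyl-4-(triisopropylsilyloxy)benzaldehyde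
Product: 6 2-(allyloxy)-3,5-diprenyl-4-(triisopropylsilyloxy)benzaldehyde
Conditions: allyl bromide, K2CO3, DMF, rt
Reagents that add atoms: allyl bromide, C=CCBr
Why: Williamson etherification of the remaining chelated phenol. The allyl ether is inert to Lewis acid with thiol and to organolithium base at low temperature, cannot transfer to the later carbanion as a silyl group would, and comes off under neutral palladium catalysis.

Step 4
Reactants: 6 2-(allyloxy)-3,5-diprenyl-4-(triisopropylsilyloxy)benzaldehyde; 7 propane-1,3-dithiol
Product: 8 2-[2-(allyloxy)-3,5-diprenyl-4-(triisopropylsilyloxy)phenyl]-1,3-dithiane
Conditions: BF3·OEt2 (10 mol%), CH2Cl2, −20 → 0 °C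
Reagents that add atoms: none
Why: Lewis acid-catalysed dithioacetalisation of an aryl aldehyde. With both phenols capped there is no ortho-prenylphenol to cyclise, and with catalytic acid at low temperature the trisubstituted alkenes, the allyl ether and the aryl silyl ether should be untouched.

Step 5
Reactants: 8 2-[2-(allyloxy)-3,5-diprenyl-4-(triisopropylsilyloxy)phenyl]-1,3-dithiane; 9 (S)-styrene oxide
Product: 11 (1R)-2-{2-[2-(allyloxy)-3,5-diprenyl-4-(triisopropylsilyloxy)phenyl]-1,3-dithian-2-yl}-1-phenylethanol, via 2-lithio-1,3-dithiane 10 (not isolated)
Conditions: n-BuLi (1.05 equiv), THF, −78 → −30 °C; then 9 (1.3 equiv), −30 °C → rt; aq. NH4Cl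
Reagents that add atoms: none
Why: n-BuLi removes the dithiane C–H, the most acidic hydrogen of 8 because the carbanion is stabilised by two sulfur atoms and the aryl ring, to give 10, a masked acyl anion for C4 (Corey–Seebach umpolung). 10 then opens the epoxide 9 by backside SN2 attack at the unsubstituted CH2 carbon, which forms the C3–C4 bond and leaves the lithium alkoxide of 11; the closest known reaction type is the alkylation of 2-aryl-2-lithio-1,3-dithianes with monosubstituted epoxides. No ring is closed and no stereocentre is created: the benzylic C–O bond of 9 is not touched, so its arrangement in space passes unchanged into 11, and the descriptor changes from S to R only because the CH2 group now ranks below phenyl. The step needs regioselectivity for the CH2 terminus over the benzylic carbon, which the bulk and the soft, delocalised character of 10 and the absence of any Lewis acid should secure. It needs site-selective deprotonation, secured by the gap of several pK units between the dithiane hydrogen and the benzylic-allylic CH2 of the prenyl groups or the OCH2 of the allyl ether, and by the low temperature. It also needs the oxygen substituents to stay in place: the ortho oxygen carries carbon and not silicon, so no 1,4 shift of silicon from oxygen to the carbanion can occur, and the silyl ether sits para to the carbanion-bearing ring carbon, out of reach and shielded by two prenyl groups.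

Step 6
Reactants: 11 (1R)-2-{2-[2-(allyloxy)-3,5-diprenyl-4-(triisopropylsilyloxy)phenyl]-1,3-dithian-2-yl}-1-phenylethanol
Product: 12 (1R)-2-{2-[2-hydroxy-3,5-diprenyl-4-(triisopropylsilyloxy)phenyl]-1,3-dithian-2-yl}-1-phenylethanol
Conditions: Pd(PPh3)4 (5 mol%), morpholine, THF, rt
Reagents that add atoms: none
Why: Tsuji–Trost-type deallylation: zerovalent palladium ionises the allyl aryl ether to a π-allyl complex of divalent palladium and the aryloxide, and morpholine takes up the allyl group irreversibly. The prenyl groups have no leaving group and stay, and the neutral medium avoids the acid that would close the freed ortho-prenylphenol to a chroman or ionise the benzylic carbinol.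

Step 7
Reactants: 12 (1R)-2-{2-[2-hydroxy-3,5-diprenyl-4-(triisopropylsilyloxy)phenyl]-1,3-dithian-2-yl}-1-phenylethanol
Product: 13 (2S)-6,8-diprenyl-7-(triisopropylsilyloxy)flavanone propane-1,3-diyl dithioketal (spiro-1,3-dithiane at C4)
Conditions: PPh3, DIAD (added slowly), THF (0.02 M), 0 °C → rt
Reagents that add atoms: none
Why: Intramolecular Mitsunobu etherification: the phenol protonates the PPh3–DIAD betaine, the benzylic alcohol becomes an alkoxyphosphonium ion, and the phenoxide displaces it from the rear in a 6-exo-tet closure of ring C, inverting C2 from R to S. High dilution favours cyclisation, and with C4 still a dithioketal neither β-elimination to a chalcone nor retro-oxa-Michael opening can occur.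

Step 8
Reactants: 13 (2S)-6,8-diprenyl-7-(triisopropylsilyloxy)flavanone propane-1,3-diyl dithioketal
Product: 14 (2S)-6,8-diprenyl-7-(triisopropylsilyloxy)flavanone
Conditions: MeI (excess), CaCO3, MeCN–H2O (4:1), 40 °C
Reagents that add atoms: water, O
Why: Alkylative dithioketal hydrolysis: S-methylation makes sulfur a leaving group, and the ring-opened thionium ion, stabilised by O1 and the 7-silyloxy group, takes up water and collapses to the ketone. The method is neither oxidative nor strongly acidic, so the prenyl alkenes, the silyl ether and C2 should be spared, and CaCO3 only neutralises the HI formed.

Step 9
Reactants: 14 (2S)-6,8-diprenyl-7-(triisopropylsilyloxy)flavanone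
Product: 15 (2S)-7-hydroxy-6,8-diprenylflavanone
Conditions: TBAF, AcOH (1:1), THF, 0 °C
Reagents that add atoms: none
Why: Fluoride cleavage of an aryl silyl ether para to a carbonyl group, which should be fast even at a hindered silicon. Acetic acid buffers the fluoride so that no phenoxide or enolate builds up, which avoids the base-induced ring opening that would racemise C2.

## Compound list

1 | 2,4-dihydroxybenzaldehyde | O=Cc1ccc(O)cc1O | starting material
2 | prenyl bromide (1-bromo-3-methylbut-2-ene) | CC(C)=CCBr | starting material
3 | 2,4-dihydroxy-3-prenylbenzaldehyde (not isolated) | O=Cc1ccc(O)c(CC=C(C)C)c1O | intermediate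
4 | 2,4-dihydroxy-3,5-diprenylbenzaldehyde | O=Cc1cc(CC=C(C)C)c(O)c(CC=C(C)C)c1O | intermediate
5 | 2-hydroxy-3,5-diprenyl-4-(triisopropylsilyloxy)benzaldehyde | O=Cc1cc(CC=C(C)C)c(O[Si](C(C)C)(C(C)C)C(C)C)c(CC=C(C)C)c1O | intermediate
6 | 2-(allyloxy)-3,5-diprenyl-4-(triisopropylsilyloxy)benzaldehyde | O=Cc1cc(CC=C(C)C)c(O[Si](C(C)C)(C(C)C)C(C)C)c(CC=C(C)C)c1OCC=C | intermediate
7 | propane-1,3-dithiol | SCCCS | starting material
8 | 2-[2-(allyloxy)-3,5-diprenyl-4-(triisopropylsilyloxy)phenyl]-1,3-dithiane | C1(SCCCS1)c1cc(CC=C(C)C)c(O[Si](C(C)C)(C(C)C)C(C)C)c(CC=C(C)C)c1OCC=C | intermediate
9 | (S)-styrene oxide ((2S)-2-phenyloxirane) | O1[C@@H](c2ccccc2)C1 | starting material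
10 | 2-lithio-1,3-dithiane derived from 8, {2-[2-(allyloxy)-3,5-diprenyl-4-(triisopropylsilyloxy)phenyl]-1,3-dithian-2-yl}lithium (not isolated) | [Li]C1(SCCCS1)c1cc(CC=C(C)C)c(O[Si](C(C)C)(C(C)C)C(C)C)c(CC=C(C)C)c1OCC=C | intermediate
11 | (1R)-2-{2-[2-(allyloxy)-3,5-diprenyl-4-(triisopropylsilyloxy)phenyl]-1,3-dithian-2-yl}-1-phenylethanol | O[C@@H](c1ccccc1)CC1(SCCCS1)c1cc(CC=C(C)C)c(O[Si](C(C)C)(C(C)C)C(C)C)c(CC=C(C)C)c1OCC=C | intermediate
12 | (1R)-2-{2-[2-hydroxy-3,5-diprenyl-4-(triisopropylsilyloxy)phenyl]-1,3-dithian-2-yl}-1-phenylethanol | O[C@@H](c1ccccc1)CC1(SCCCS1)c1cc(CC=C(C)C)c(O[Si](C(C)C)(C(C)C)C(C)C)c(CC=C(C)C)c1O | intermediate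
13 | (2S)-6,8-diprenyl-7-(triisopropylsilyloxy)flavanone propane-1,3-diyl dithioketal | CC(C)=CCc1cc2c(c(CC=C(C)C)c1O[Si](C(C)C)(C(C)C)C(C)C)O[C@H](c1ccccc1)CC21SCCCS1 | intermediate
14 | (2S)-6,8-diprenyl-7-(triisopropylsilyloxy)flavanone | CC(C)=CCc1cc2c(c(CC=C(C)C)c1O[Si](C(C)C)(C(C)C)C(C)C)O[C@H](c1ccccc1)CC2=O | intermediate
15 | (2S)-7-hydroxy-6,8-diprenylflavanone | CC(C)=CCc1cc2c(c(CC=C(C)C)c1O)O[C@H](c1ccccc1)CC2=O | target

## Step count and least certain steps

Total step count: 9. Longest linear sequence: 9 steps (1 → 15); 2, 7 and 9 are purchased and enter directly.

**Step 5 (key step).** The most likely failure is slow or incomplete opening of 9 by the hindered, charge-delocalised anion 10. That would give time for the anion to decompose at the neighbouring allyl ether (allyl transfer or deprotonation) and for some attack at the benzylic carbon of the epoxide. The fallback makes the same C3–C4 bond by alkylation at a primary halide instead of an epoxide. From 8, the anion 10 is generated as before and alkylated with (S)-(2-bromo-1-phenylethoxy)triethylsilane F1, prepared from commercial (S)-2-bromo-1-phenylethanol with TESCl and imidazole. Displacement of bromide at CH2 cannot give a regioisomer and leaves the stereocentre alone, so it should give [(1R)-2-{2-[2-(allyloxy)-3,5-diprenyl-4-(triisopropylsilyloxy)phenyl]-1,3-dithian-2-yl}-1-phenylethoxy]triethylsilane F2. PPTS in MeOH at rt then removes the alkyl triethylsilyl ether but not the aryl triisopropylsilyl ether, and the route is rejoined at 11.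

**Step 1.** The most likely failure is competing O-alkylation, arrest at the mono-prenyl stage of 3 and double alkylation at one ring carbon with loss of aromaticity, giving a low conversion to 4 and a difficult separation. The fallback fixes the positions with halogen instead of relying on the selectivity of the phenoxide. From 1, iodination of both activated ring positions (N-iodosuccinimide, MeCN, rt) gives 2,4-dihydroxy-3,5-diiodobenzaldehyde F3. A double Stille coupling with tributyl(3-methylbut-2-en-1-yl)stannane (Pd(PPh3)4, DMF, 90 °C), which couples at the unsubstituted allyl terminus, then returns to the route at 4.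

**Step 7.** The most likely failure is elimination from the alkoxyphosphonium ion to the styrene, or partial ionisation at benzylic C2 that lowers the enantiomeric purity. Both become more likely if the hindered phenol attacks slowly. The fallback separates activation from displacement. From 11, while the phenol is still allylated, the carbinol is converted into (1R)-2-{2-[2-(allyloxy)-3,5-diprenyl-4-(triisopropylsilyloxy)phenyl]-1,3-dithian-2-yl}-1-phenylethyl methanesulfonate F4 (MsCl, Et3N, CH2Cl2, −20 °C, used cold and without purification). Pd(PPh3)4 with NaBH4 in THF then removes the allyl group, and the sodium aryloxide formed displaces the mesylate intramolecularly with inversion, so the route is rejoined at 13 without passing through 12.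

**Step 8.** The most likely failure is sluggish S-methylation at the spiro-fused, hindered dithioketal. On prolonged heating this could be followed by slow loss of C2 configuration through reversible ring opening of the product in the carbonate buffer, or by desilylation and O-methylation of the liberated phenol. The fallback makes ionisation easier by raising the oxidation state of sulfur instead of alkylating it. From 13, NaIO4 (1 equiv, aq. MeOH, 0 °C) oxidises one sulfur to give (2S)-6,8-diprenyl-7-(triisopropylsilyloxy)flavanone propane-1,3-diyl dithioketal S-oxide F5 as a mixture of diastereomers. Dilute aqueous HCl in THF at rt then hydrolyses it, since the protonated sulfinyl group leaves far more readily than a thioether, and the route is rejoined at 14.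

## Further compounds

F1 | step 5 | (S)-(2-bromo-1-phenylethoxy)triethylsilane | CC[Si](CC)(CC)O[C@@H](c1ccccc1)CBr
F2 | step 5 | [(1R)-2-{2-[2-(allyloxy)-3,5-diprenyl-4-(triisopropylsilyloxy)phenyl]-1,3-dithian-2-yl}-1-phenylethoxy]triethylsilane | CC[Si](CC)(CC)O[C@@H](c1ccccc1)CC1(SCCCS1)c1cc(CC=C(C)C)c(O[Si](C(C)C)(C(C)C)C(C)C)c(CC=C(C)C)c1OCC=C
F3 | step 1 | 2,4-dihydroxy-3,5-diiodobenzaldehyde | O=Cc1cc(I)c(O)c(I)c1O
F4 | step 7 | (1R)-2-{2-[2-(allyloxy)-3,5-diprenyl-4-(triisopropylsilyloxy)phenyl]-1,3-dithian-2-yl}-1-phenylethyl methanesulfonate | CS(=O)(=O)O[C@@H](c1ccccc1)CC1(SCCCS1)c1cc(CC=C(C)C)c(O[Si](C(C)C)(C(C)C)C(C)C)c(CC=C(C)C)c1OCC=C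
F5 | step 8 | (2S)-6,8-diprenyl-7-(triisopropylsilyloxy)flavanone propane-1,3-diyl dithioketal S-oxide (mixture of diastereomers at sulfur and C4) | CC(C)=CCc1cc2c(c(CC=C(C)C)c1O[Si](C(C)C)(C(C)C)C(C)C)O[C@H](c1ccccc1)CC21SCCCS1=O
A1 | alternative 1 | (3E)-1-diazo-7-methylocta-3,6-dien-2-one | [N-]=[N+]=CC(=O)/C=C/CC=C(C)C
A2 | alternative 1 | triisopropyl[(5-methylhex-4-en-1-yn-1-yl)oxy]silane | CC(C)=CCC#CO[Si](C(C)C)(C(C)C)C(C)C
A3 | alternative 1 | 2,6-diprenyl-3-(triisopropylsilyloxy)phenol | Oc1c(CC=C(C)C)ccc(O[Si](C(C)C)(C(C)C)C(C)C)c1CC=C(C)C
A4 | alternative 2 | 6-(dimethoxymethyl)-2,4-diprenyl-3-(tert-butyldimethylsilyloxy)phenol | COC(OC)c1cc(CC=C(C)C)c(O[Si](C)(C)C(C)(C)C)c(CC=C(C)C)c1O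
A5 | alternative 2 | styrene | C=Cc1ccccc1
A6 | alternative 2 | (2S,4S)-4-methoxy-7-(tert-butyldimethylsilyloxy)-6,8-diprenylflavan (2,4-cis) | CC(C)=CCc1cc2c(c(CC=C(C)C)c1O[Si](C)(C)C(C)(C)C)O[C@H](c1ccccc1)C[C@@H]2OC
A7 | alternative 3 | 7-(tert-butyldimethylsilyloxy)-6,8-diprenylchromone (4H-chromen-4-one) | O=c1ccoc2c(CC=C(C)C)c(O[Si](C)(C)C(C)(C)C)c(CC=C(C)C)cc12
A8 | alternative 3 | phenylboronic acid | OB(O)c1ccccc1
A9 | alternative 3 | (2S)-7-(tert-butyldimethylsilyloxy)-6,8-diprenylflavanone | CC(C)=CCc1cc2c(c(CC=C(C)C)c1O[Si](C)(C)C(C)(C)C)O[C@H](c1ccccc1)CC2=O
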